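You cannot get more Z from this flask than its 0.700 equiv of E allows, since J + E -> Z spends one E on each Z; what you need to know is how far below that ceiling the flask ends, and how that distance moves with the charge of Q.

| setting | north-west | north-east | flask |
|---|---|---|---|
| J | 22 mM | 22 mM | 22 mM |
| E | 0.70 equiv | 0.70 equiv | 0.700 equiv |
| Q | 0.28 equiv | 0.44 equiv | 0.200 equiv |
| remark | run made earlier | run made earlier |  |
| time |  |  | 30 h |

| run | time / h | J / % | Z / % |
|---|---|---|---|
| north-west | 2.00 | 28.6 | 38.2 |
| north-west | 6.00 | 21.9 | 46.2 |
| north-west | 10.0 | 21.9 | 47.3 |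
| north-west | 15.0 | 20.9 | 47.0 |
| north-west | 25.0 | 21.4 | 47.6 |
| north-west | 30.0 | 21.0 | 47.1 |
| north-east | 2.00 | 23.0 | 34.4 |
| north-east | 6.00 | 15.9 | 41.0 |
| north-east | 10.0 | 15.9 | 42.5 |
| north-east | 15.0 | 15.1 | 42.8 |
| north-east | 25.0 | 15.1 | 42.8 |
| north-east | 30.0 | 14.9 | 43.2 |

(scatter of a reading: 0.3 percentage points)

- on the list of suspects stand: J + E -> Z; J <-> L; J + Q -> X; E -> G; Q + E -> D
- what has gone from J into another species counts as reacted, even if it can come back

- how much of the J has reacted by 30 h
- how much Z there is at 30 h, in percent of the J charged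

The flask looks nearly like the north-west run, with the same J and E but 0.200 equiv of Q against 0.28 equiv. In both earlier runs J and Z stand still from about 10.0 h with J present, so I take E for the limiting reagent. Between north-west and north-east, Z at 30.0 h goes from 47.1% to 43.2% as Q rises, which reads as 0.244 of Z lost per unit of Q added, both as fractions of the J charged: the price of Q, a reading that carries the scatter. J falls too, by 0.381 per unit. So the flask, with less Q than north-west, should end higher in Z, at 49.1%, and my conversion, with L counted as reacted, is 76.0%.

The forecast, built on balances of J and E and noting “Linear extrapolation of the two runs agrees”, gives a conversion of 76% (74% to 78%) and Z of 49.2% (47.8% to 50.6%), its Z a shade above mine.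

The flask gives a conversion of 75.2% and Z of 49.2%, both inside the forecast's ranges.

    J + E → Z (k = 61.0 M⁻¹ h⁻¹)
    J ⇌ L (K = 0.360, k = 8.90 h⁻¹)
    J + Q → X (k = 150 M⁻¹ h⁻¹)
    E → G (k = 0.210 h⁻¹)
    Q + E → D (k = 32.0 M⁻¹ h⁻¹)

With E at 0.584 equiv, the conversion would lie outside the forecast's range. Now carry the price from this flask to its neighbour, the same recipe with 0.500 equiv of Q: taking the price times the added Q from 49.2% leaves 41.9% of Z, and that neighbour gives 41.0%, with X at 41.8%.

The earlier runs and the new flask come from a simulation from invented constants.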